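The earlier runs and the new flask were computed for substances that don't exist; scatter was added.

4 questions stand on this flask, and I start my answers from one rate.

| flask | substrate | other conformer | temperature | remark | time |
|---|---|---|---|---|---|
| delta | 5 mM | 1.25 mM | 0 °C | the very flask that is asked about, followed so far |  |
| beta | 5 mM | 0.62 mM | 0 °C | run made earlier |  |
| flask | 5.0 mM | 1.25 mM | 0 °C |  | 3.0 min |

- delta (time / s: target / %): 15.0: 48.2; 30.0: 67.2; 50.0: 73.6; 60.0: 74.0; 80.0: 71.9; 90.0: 67.7; 120: 63.5
- beta (time / s: target / %): 10.0: 35.8; 12.0: 39.4; 20.0: 56.5; 30.0: 68.4; 40.0: 72.8; 60.0: 75.8; 80.0: 71.8

(readings scatter by 1 percentage point)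

- north-east: at 3.0 min raise the temperature by 25 K, then wait 50 s
- north-west: at 3.0 min add substrate, 50.0% of the amount charged, then wait 50 s
- north: at 3.0 min take out 90% of the target then present, then wait 50 s
- west: change nothing and wait 50 s more

- percent here means substrate units held: one self-condensation product counts as two
- target taken out counts as made
- the earlier runs were read with a standard deviation of 1 percentage point
- steps thought possible: substrate <-> other conformer; substrate -> target; target <-> isomer of the product; other conformer -> isomer of the product; 2 other conformer -> self-condensation product
- the earlier runs do not show what temperature does; that part of a forecast is a guess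
- additions bring no volume worth counting

1. target, in percent of the substrate and other conformer together first charged, at 3.0 min
2. what to do for the largest gain in target; "none" if nothing gains more than 2 percentage points (north-east / north-west / north / west / none)
3. target present, with what was taken out counted in, in percent of the substrate and other conformer together first charged, after north-west
4. target present, with what was taken out counted in, in percent of the substrate and other conformer together first charged, after west

I draw the target curve first. The delta run is this flask followed so far. The beta run had half the other conformer, yet at 30.0 s the two read 67.2% and 68.4%. So I treat substrate and other conformer as one pool, a pre-equilibrium, that empties at first order.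

Let κ be the pool's first-order rate of emptying, read from the first beta reading as if what has left the pool stands as target. This gives κ = 0.0443 s⁻¹. It runs low if any isomer of the product has already formed.

At the highest delta reading, 74.0% at 60.0 s, κ leaves 7.01% in the pool. So by this reckoning some 19 percentage points stand elsewhere. At 3.0 min, κ leaves 0.0344% in the pool, so by then the target curve is a falling branch.

The last two delta readings fall at 0.00213 s⁻¹. Carried on from 120 s, that gives my 55.9% now. The level this branch runs into is not in the readings.

For north-west, the 2.50 mM added is 40.0% of the charge. In 50 s, κ empties 89.1% of it, which moves 36 points out of the pool. I choose north-west, and north-east stays a guess.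

The forecast gives 53% now, a little under mine, with 47% after west and 78% after north-west. It chooses north-west, and of north-east it says “warming likely speeds the loss”.

The flask gives 56.6%, 53.4% after west and 83.5% after north-west. Its best is north-east, gaining 38 points, more than the 27 points of north-west.

    substrate ⇌ other conformer (K = 0.00630, k = 0.0150 s⁻¹, Ea = 79.0 kJ mol⁻¹, ΔH = −29.0 kJ mol⁻¹)
    substrate → target (k = 0.0490 s⁻¹, Ea = 71.0 kJ mol⁻¹)
    target ⇌ isomer of the product (K = 1.00, k = 0.00620 s⁻¹, Ea = 80.0 kJ mol⁻¹, ΔH = −78.0 kJ mol⁻¹)
    other conformer → isomer of the product (k = 0.130 s⁻¹, Ea = 72.0 kJ mol⁻¹)
    2 other conformer → self-condensation product (k = 40.0 L mol⁻¹ s⁻¹, Ea = 38.0 kJ mol⁻¹)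
    (constants at 0 °C)

At 3.0 min the flask holds 0.0133% substrate and 43.0% isomer of the product, and the north-east gain is smaller than that isomer. With κ, north-west moves 36 points out of the pool, and the target after north-west stands 30 points above the target after west.

On the neighbour flask left until 50 s, κ leaves 10.9% in the pool. That neighbour flask, computed, holds 8.28% substrate and 0.0505% other conformer.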